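## The problem

CNP0219255.1 (30) is an eudesmane: a trans-fused decalin in which ring A (C1–C5, C10) carries all four ring stereocentres, C3 and C4 as a cis (3α,4α) diol and the ring-fusion pair C5 (α-H) and C10 (β-methyl), while ring B (C5–C10) has none. Two of these centres are fully substituted and stand 1,3 to each other with syn-axial methyl groups (oxygenated C4 and all-carbon C10), so the bonds to them have to be made early. The configuration can be relayed: the trans relation of C5 and C10 can be written into the geometry of an alkene, and once both are set they shield the β face of ring A, so a syn dioxygenation of a C3=C4 alkene should place both oxygens α. The two hydroxyls are acylated differently. The secondary O3 carries the hindered (2S,3R)-2,3-dimethyloxirane-2-carboxylic acid (18), whose two stereocentres are independent of the ring and need reagent control. The tertiary O4 carries an acetate that would migrate to a free O3, so the acetate must follow the ester. Ring B holds a 2-substituted enone (C6=C7–C8=O) with a tertiary carbinol (C11) on C7; this β-hydroxy enone, the epoxide, the tertiary acetate and the γ-hydrogen at C5 exclude strong acid, strong base and hard nucleophiles late in the route. The enabling feature is the trisubstituted C6=C7 bond: C6 hangs on C5, C7 is tied through C8 and C9 to C10, and because ring B has no stereocentre it can be closed last by olefin metathesis between a vinyl group on C5 and a 1,1-disubstituted enone alkene on the C10 side chain.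

## Retrosynthesis

30 ⇒ 29. Only the O–Si bond at C11 is cut. The tertiary carbinol is the one hydroxyl that must stay masked while the C4 hydroxyl is acetylated and while the coupling and ring closure are run; a triethylsilyl ether on a tertiary centre should survive these and leave under buffered, non-basic conditions. 29 is no simpler than 30, but every demanding reaction now lies before the last step.

29 ⇒ 28. The C6=C7 bond is cut (ring-closing metathesis forward). An aldol-type closure of the same bond would need an aldehyde on C5, epimerisable and β to the C4 acetate; closing C5–C10 or C9–C10 instead would create a quaternary centre late. Metathesis is neutral, makes no stereocentre and turns the bicycle into monocyclic 28 with two alkene-bearing arms. An acetal on the 3,4-diol was weighed and set aside: its acidic removal after ring closure would endanger the silyl ether, and the C4 acetylation would then face two tertiary alcohols. 28 therefore already carries the C3 ester and the C4 acetate. The forward reaction must close onto a hindered, electron-poor alkene.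

28 ⇒ 27 ⇒ 23 + 26. After adjusting C8 to the alcohol (27), the C7–C8 bond is cut into aldehyde 23 and alkenyl triflate 26. A C8–C9 cut would demand substitution at a neopentyl carbon, and a C7–C11 cut a hydroxyalkylation of a vinyl ketone by a ketone. The chosen cut is convergent and needs a coupling that tolerates esters and an epoxide. 26 comes from commercial ketone 24 through silyl ether 25; the ketone has one enolisable position, so the enol triflate is regiodefined.

23 ⇒ 21. The C8 aldehyde is traced to a terminal alkyne (C9≡C8) by way of alkenylborane 22. A free CH2–CHO arm could not be carried: it would form lactols with the C4 or C6 hydroxyl and react with ylides. The alkyne is inert to everything between its formation and step 17, and the forward step must select it over the C5 vinyl group.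

21 ⇒ 20 ⇒ 14 + 18. The two acyl C–O bonds are cut, acetate first, then the ester (through mixed anhydride 19). The order is forced by the migration argument above. Diol 14 has no other hydroxyl, so the secondary/tertiary difference alone should direct the esterification. Acid 18 goes back through epoxy alcohol 17 and allylic alcohol 16 to tiglic acid 15, an asymmetric epoxidation setting both epoxide centres.

14 ⇒ 13 ⇒ 12 ⇒ 11 ⇒ 10. The C6=CH2 bond is cut (methylenation of aldehyde 12), and the aldehyde is traced to the primary alcohol of 11. The diol is held as an acetonide (11–13) only for these two steps, because a free C4 hydroxyl would be β to the aldehyde (retro-aldol) and the C3 hydroxyl would be oxidised. The acetal is removed at 13, where no sensitive group is present.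

10 ⇒ 9. Both C–O bonds at C3 and C4 are cut (syn-dihydroxylation forward). The neighbouring option, hydroxylation at C4 of a C3 ketone followed by reduction, was rejected: hydride delivery to a 4-hydroxy-4-methyl-3-ketone, anti to the axial methyl or directed by the hydroxyl, is expected to give the trans diol. Alkene 9 has two fewer stereocentres, and the forward step needs only face selection by C5 and C10.

9 ⇒ 8. The alkyne carbon C8 is removed again (one-carbon homologation of a non-enolisable aldehyde) and the primary alcohol is returned to its acetate. Both changes happen in one forward operation.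

8 ⇒ 7 ⇒ 6 ⇒ 5. The C3=C4 alkene is traced through enol triflate 7 and silyl enol ether 6 to ketone 5. This costs three steps but places the alkene where the cycloaddition cannot; it asks for enolisation towards the more substituted side.

5 ⇒ 4 ⇒ 2 + 3 (2 ⇐ 1). The C4–C5 and C1–C10 bonds are cut (Diels–Alder). Dienophile 3 already holds the C10 methyl, the C9 carbon as a formyl group and C6 as an acetoxymethyl group, and its E geometry fixes the trans relation of the two future arms. Diene 2, from enone 1, brings the C4 methyl and the C3 oxygen and controls the regiochemistry. A chiral Lewis acid must supply the absolute configuration.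

## Roads not taken

Alternative 1: The cut is the C5–C10 bond, which unfolds the decalin into the ten-membered ring of germacrone A1. Forward, a confined chiral Brønsted acid would protonate C1, the C10 cation would be captured by C5 of the C4=C5 alkene, and loss of a proton from C3 would give eudesma-3,7(11)-dien-8-one A2 with both ring-fusion centres. The merit is great: A1 is commercial, one step builds the whole skeleton, the C3=C4 alkene is ready for α-face syn-dihydroxylation, and what remains is an oxidative shift of the C7=C11 bond to C6=C7 with oxygen at C11 plus two acylations. In step count this road is clearly better than the chosen one. Its weakness is that everything rests on one step without close analogy: A1 has no stereocentre, so the catalyst must choose between enantiomeric ring conformers, control cis versus trans fusion, and steer proton loss to C3 rather than C15 or C5, all in the presence of an acid-labile cross-conjugated enone. The later transposition must also pick the C6 hydrogens over two allylic methyl groups. Against the brevity, the chosen plan sets stereocentres that each arise from a reaction class with an established facial model, and a skeleton that does not depend on the fate of a carbocation.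

Alternative 2: The cut is the C9–C10 bond: the enone β-keto ester A3 would cyclise under a chiral bifunctional base, C9 adding to the enone β-carbon C10, and protonation at C5 would give the trans-fused β-keto ester A4. The reaction class is dependable, the bicycle is formed early, and the C8 oxygen and a C4 ketone are in place for later work; the activating ester would also help a regioselective functionalisation at C7. For this target the weak points are several. The acceptor is a β,β-disubstituted enone, a poor partner for a reaction that must form the quaternary C10 with high selectivity. The trans fusion depends on a protonation that often favours cis. The ester at C9 is not in the target and must be removed. Ring A needs the same conversion of a ketone into the 4-methyl-Δ3 alkene and dihydroxylation as in the chosen plan, and ring B still needs C11 and the C6=C7 unsaturation. It avoids the risk of a late ring closure, which is a real advantage, but it is longer, and its stereo-determining step is less secure than a cycloaddition whose relative configuration is fixed by alkene geometry.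

Alternative 3: The cuts are C5–C10 and C6–C7 together: the acyclic trienone A5 would undergo a catalytic asymmetric intramolecular Diels–Alder reaction, the vinyl ketone adding across the silyloxydiene, to give the decalone A6 after equilibration at C5. Both rings form at once from an achiral chain, and the C4 ketone and the C8 enol ether are differentiated on arrival; the route to a bicyclic intermediate is shorter than the chosen one. The difficulties are that the diene terminus C10 is fully substituted, that asymmetric catalysis of such a closure is little developed, and that trans fusion is to be reached by epimerisation next to the C4 ketone, where an angular methyl group leaves cis and trans decalones close in energy. The enol ether also points reactivity to C9 rather than C7, and ring A needs the same late methyl and diol work as in Alternative 2. The chosen plan gives up the early bicycle but fixes C5 and C10 irreversibly in its first stereo-defining step.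

Key step: step 22

Assumption: the proline-derived oxazaborolidinium catalysts are taken to follow their usual facial model for 2-substituted enals, under which the (R)-catalyst exposes the C2-si face of enal 3; were the sense the reverse, the (S)-catalyst would be used and nothing else changes.

## Route

Step 1
Reactants: 1 pent-1-en-3-one
Product: 2 (Z)-3-(triisopropylsilyloxy)penta-1,3-diene
Conditions: TIPSOTf, Et3N, Et2O, 0 °C to rt
Reagents that add atoms: triisopropylsilyl trifluoromethanesulfonate, CC(C)[Si](OS(=O)(=O)C(F)(F)F)(C(C)C)C(C)C
Why: Soft enolisation (silyl triflate and amine, silyl dienol ether formation) should give mainly the Z enol ether, whose terminal methyl lies outside the s-cis diene; only this isomer is a competent Diels–Alder diene, so any E isomer is left behind in step 2.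

Step 2
Reactants: 2 (Z)-3-(triisopropylsilyloxy)penta-1,3-diene; 3 (E)-4-acetoxy-2-methylbut-2-enal
Product: 5 [(1S,6S)-6-formyl-2,6-dimethyl-3-oxocyclohexyl]methyl acetate (C2 epimers), via silyl enol ether cycloadduct 4 (not isolated)
Conditions: (R)-B-(o-tolyl)oxazaborolidine from (R)-α,α-diphenylprolinol, activated with Tf2NH (20 mol%), CH2Cl2, −78 to −40 °C; then 2 M HCl, THF, rt
Reagents that add atoms: none
Why: Catalytic enantioselective Diels–Alder reaction of a 2-substituted enal: the silyloxy group makes the methyl-bearing diene terminus nucleophilic, so it bonds to the enal β-carbon (future C5) and the CH2 terminus closes onto the α-carbon (future quaternary C10). The E geometry of 3 is transferred suprafacially (acetoxymethyl cis to the C10 methyl, trans to formyl) and the catalyst face sets both centres (S,S here, the C5/C10 configuration of the target); the methyl-bearing carbon next to the ketone is left as a mixture because it is flattened in step 3.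

Step 3
Reactants: 5 [(1S,6S)-6-formyl-2,6-dimethyl-3-oxocyclohexyl]methyl acetate
Product: 6 [(1S,6S)-6-formyl-2,6-dimethyl-3-(trimethylsilyloxy)cyclohex-2-en-1-yl]methyl acetate
Conditions: TMSCl, NaI, Et3N, MeCN, rt
Reagents that add atoms: chlorotrimethylsilane, C[Si](C)(C)Cl
Why: Thermodynamic silyl enol ether formation (iodotrimethylsilane made in situ, equilibrating with amine) should favour the tetrasubstituted C3=C4 isomer; both epimers of 5 converge, and the aldehyde, which has no α-hydrogen, and the acetate are not enolised.

Step 4
Reactants: 6 [(1S,6S)-6-formyl-2,6-dimethyl-3-(trimethylsilyloxy)cyclohex-2-en-1-yl]methyl acetate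
Product: 7 [(1S,6S)-6-formyl-2,6-dimethyl-3-(trifluoromethanesulfonyloxy)cyclohex-2-en-1-yl]methyl acetate
Conditions: CsF, PhNTf2, DME, rt
Reagents that add atoms: N-phenylbis(trifluoromethanesulfonimide), O=S(=O)(N(c1ccccc1)S(=O)(=O)C(F)(F)F)C(F)(F)F
Why: Fluoride-induced desilylation releases the enolate regiospecifically and the triflimide traps it on oxygen (enol triflate formation from a silyl enol ether); no amide or alkyllithium base is used, so the aldehyde and acetate are spared and the double bond stays at C3=C4.

Step 5
Reactants: 7 [(1S,6S)-6-formyl-2,6-dimethyl-3-(trifluoromethanesulfonyloxy)cyclohex-2-en-1-yl]methyl acetate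
Product: 8 [(1S,6S)-6-formyl-2,6-dimethylcyclohex-2-en-1-yl]methyl acetate
Conditions: Pd(OAc)2 (5 mol%), PPh3, HCO2H, Bu3N, DMF, 60 °C
Reagents that add atoms: none
Why: Palladium-catalysed formate reduction of an enol triflate (oxidative addition, hydride from formate with loss of CO2, reductive elimination) replaces the triflate by hydrogen without moving the alkene; any C2=C3 isomer from step 3 is removed by chromatography here.

Step 6
Reactants: 8 [(1S,6S)-6-formyl-2,6-dimethylcyclohex-2-en-1-yl]methyl acetate
Product: 9 [(1S,6S)-6-ethynyl-2,6-dimethylcyclohex-2-en-1-yl]methanol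
Conditions: dimethyl (1-diazo-2-oxopropyl)phosphonate, K2CO3, MeOH, 0 °C to rt
Reagents that add atoms: dimethyl (1-diazo-2-oxopropyl)phosphonate, COP(=O)(OC)C(=[N+]=[N-])C(C)=O
Why: Seyferth–Gilbert homologation in the Ohira–Bestmann form turns the non-enolisable aldehyde into the terminal alkyne (C9≡C8), and the same basic methanol cleaves the primary acetate; the alkyne is the masked CH2–CHO arm, inert to the oxidations, the ylide and the acid that follow.

Step 7
Reactants: 9 [(1S,6S)-6-ethynyl-2,6-dimethylcyclohex-2-en-1-yl]methanol
Product: 10 (1R,2S,3S,4S)-4-ethynyl-3-(hydroxymethyl)-2,4-dimethylcyclohexane-1,2-diol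
Conditions: OsO4 (2 mol%), NMO, acetone/H2O, 0 °C to rt
Reagents that add atoms: osmium tetroxide, O=[Os](=O)(=O)=O; N-methylmorpholine N-oxide, C[N+]1([O-])CCOCC1; water, O
Why: Catalytic syn-dihydroxylation (Upjohn conditions) of the trisubstituted ring alkene: the reagent should approach anti to the adjacent C5 hydroxymethyl group and the C10 methyl group, on the face bearing only the slim ethynyl group, which sets C3 and C4 together (both oxygens α and cis); the alkyne reacts far more slowly.

Step 8
Reactants: 10 (1R,2S,3S,4S)-4-ethynyl-3-(hydroxymethyl)-2,4-dimethylcyclohexane-1,2-diol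
Product: 11 [(3aS,4S,5S,7aR)-5-ethynyl-2,2,3a,5-tetramethylhexahydro-1,3-benzodioxol-4-yl]methanol
Conditions: Me2C(OMe)2, PPTS (cat.), acetone, rt
Reagents that add atoms: 2,2-dimethoxypropane, COC(C)(C)OC
Why: Acid-catalysed acetonide formation under equilibrating conditions takes the cis-1,2-diol as the five-membered dioxolane in preference to the 1,3-related C4/C6 pair and leaves the primary alcohol free; it covers the C4 hydroxyl, otherwise β to the aldehyde of step 9, and the oxidisable C3 hydroxyl.

Step 9
Reactants: 11 [(3aS,4S,5S,7aR)-5-ethynyl-2,2,3a,5-tetramethylhexahydro-1,3-benzodioxol-4-yl]methanol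
Product: 12 (3aS,4R,5S,7aR)-5-ethynyl-2,2,3a,5-tetramethylhexahydro-1,3-benzodioxole-4-carbaldehyde
Conditions: DMP, NaHCO3, CH2Cl2, 0 °C to rt
Reagents that add atoms: none
Why: Dess–Martin oxidation of the primary alcohol under buffered, non-basic conditions, so the new aldehyde should not epimerise at C5 (its descriptor changes only through the CIP priorities).

Step 10
Reactants: 12 (3aS,4R,5S,7aR)-5-ethynyl-2,2,3a,5-tetramethylhexahydro-1,3-benzodioxole-4-carbaldehyde
Product: 13 (3aS,4R,5S,7aR)-4-ethenyl-5-ethynyl-2,2,3a,5-tetramethylhexahydro-1,3-benzodioxole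
Conditions: Ph3PCH3Br, KHMDS, THF, −78 to 0 °C
Reagents that add atoms: methyltriphenylphosphonium bromide, C[P+](c1ccccc1)(c1ccccc1)c1ccccc1.[Br-]
Why: Wittig methylenation with the smallest ylide should add to the hindered aldehyde faster than it removes the shielded C5 hydrogen, installing the vinyl group (C6 plus the carbon later lost in the metathesis) with C5 intact.

Step 11
Reactants: 13 (3aS,4R,5S,7aR)-4-ethenyl-5-ethynyl-2,2,3a,5-tetramethylhexahydro-1,3-benzodioxole
Product: 14 (1R,2S,3R,4S)-3-ethenyl-4-ethynyl-2,4-dimethylcyclohexane-1,2-diol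
Conditions: AcOH/H2O (4:1), 50 °C
Reagents that add atoms: none
Why: Acid hydrolysis of the isopropylidene acetal; the molecule holds only an alkyne, an alkene and the diol at this point, so nothing else is at risk.

Step 12
Reactants: 15 tiglic acid
Product: 16 (E)-2-methylbut-2-en-1-ol
Conditions: LiAlH4, Et2O, 0 °C to rt
Reagents that add atoms: none
Why: Hydride reduction of the carboxylic acid to the allylic alcohol; the trisubstituted alkene is not reduced and keeps its E geometry.

Step 13
Reactants: 16 (E)-2-methylbut-2-en-1-ol
Product: 17 [(2R,3R)-2,3-dimethyloxiran-2-yl]methanol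
Conditions: Ti(Oi-Pr)4 (10 mol%), D-(−)-diethyl tartrate (12 mol%), t-BuOOH, 4 Å MS, CH2Cl2, −20 °C
Reagents that add atoms: tert-butyl hydroperoxide, CC(C)(C)OO
Why: Sharpless asymmetric epoxidation: D-(−)-tartrate is the antipode of the ligand that converts E-allylic alcohols of this substitution pattern into (2S,3S)-epoxy alcohols, so the (2R,3R)-epoxide is expected, and syn oxygen transfer keeps the two methyl groups cis.

Step 14
Reactants: 17 [(2R,3R)-2,3-dimethyloxiran-2-yl]methanol
Product: 18 (2S,3R)-2,3-dimethyloxirane-2-carboxylic acid
Conditions: RuCl3·xH2O (2 mol%), NaIO4, MeCN/EtOAc/H2O, 0 °C to rt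
Reagents that add atoms: sodium periodate, [Na+].[O-]I(=O)(=O)=O; water, O
Why: Ruthenium tetroxide-catalysed oxidation of the primary alcohol to the acid, a standard passage from epoxy alcohols to glycidic acids; C2 is quaternary and cannot epimerise, and its descriptor changes from R to S only because the carboxyl group outranks C3.

Step 15
Reactants: 14 (1R,2S,3R,4S)-3-ethenyl-4-ethynyl-2,4-dimethylcyclohexane-1,2-diol; 18 (2S,3R)-2,3-dimethyloxirane-2-carboxylic acid
Product: 20 (1R,2S,3R,4S)-3-ethenyl-4-ethynyl-2-hydroxy-2,4-dimethylcyclohexyl (2S,3R)-2,3-dimethyloxirane-2-carboxylate, via mixed anhydride 19 (not isolated)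
Conditions: 18, 2,4,6-Cl3C6H2COCl, Et3N, THF, rt; then 14, DMAP, toluene, rt to 40 °C
Reagents that add atoms: none
Why: Yamaguchi esterification: the acid is activated as its mixed anhydride and transferred by DMAP to the secondary C3 hydroxyl, the tertiary C4 hydroxyl being too hindered to compete; no stereocentre is touched and the epoxide meets neither free acid chloride nor Lewis acid.

Step 16
Reactants: 20 (1R,2S,3R,4S)-3-ethenyl-4-ethynyl-2-hydroxy-2,4-dimethylcyclohexyl (2S,3R)-2,3-dimethyloxirane-2-carboxylate
Product: 21 (1R,2S,3R,4S)-2-acetoxy-3-ethenyl-4-ethynyl-2,4-dimethylcyclohexyl (2S,3R)-2,3-dimethyloxirane-2-carboxylate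
Conditions: Ac2O, DMAP, Et3N, toluene, 60 °C
Reagents that add atoms: acetic anhydride, CC(=O)OC(C)=O
Why: DMAP-catalysed acylation of the tertiary alcohol under forcing conditions; O3 is already blocked by a bulky ester that has no tendency to move to a tertiary oxygen, so no acyl migration is expected, and alkyne, alkene and epoxide are inert.

Step 17
Reactants: 21 (1R,2S,3R,4S)-2-acetoxy-3-ethenyl-4-ethynyl-2,4-dimethylcyclohexyl (2S,3R)-2,3-dimethyloxirane-2-carboxylate
Product: 23 (1R,2S,3R,4R)-2-acetoxy-3-ethenyl-2,4-dimethyl-4-(2-oxoethyl)cyclohexyl (2S,3R)-2,3-dimethyloxirane-2-carboxylate, via alkenylborane 22 (not isolated)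
Conditions: Cy2BH, THF, 0 °C; then 30% H2O2, pH 7 phosphate buffer, 0 °C to rt
Reagents that add atoms: hydrogen peroxide, OO
Why: Anti-Markovnikov hydroboration–oxidation of a terminal alkyne with a dialkylborane gives the aldehyde through the (E)-alkenylborane; the bulky borane should prefer the linear alkyne to the vinyl group flanked by two quaternary carbons and does not reduce esters, and the buffered oxidation avoids ester hydrolysis.

Step 18
Reactants: 24 3-hydroxy-3-methylbutan-2-one
Product: 25 3-methyl-3-(triethylsilyloxy)butan-2-one
Conditions: TESOTf, 2,6-lutidine, CH2Cl2, 0 °C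
Reagents that add atoms: triethylsilyl trifluoromethanesulfonate, CC[Si](CC)(CC)OS(=O)(=O)C(F)(F)F
Why: Silylation of a tertiary alcohol with a silyl triflate and a hindered base, the standard method when a silyl chloride is too slow.

Step 19
Reactants: 25 3-methyl-3-(triethylsilyloxy)butan-2-one
Product: 26 3-methyl-3-(triethylsilyloxy)but-1-en-2-yl trifluoromethanesulfonate
Conditions: KHMDS, THF, −78 °C; then PhNTf2
Reagents that add atoms: N-phenylbis(trifluoromethanesulfonimide), O=S(=O)(N(c1ccccc1)S(=O)(=O)C(F)(F)F)C(F)(F)F
Why: Enolate O-triflation: the ketone can enolise only towards its methyl group, so the 1,1-disubstituted enol triflate (C7 with its =CH2 and C11) forms without a regiochemical choice.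

Step 20
Reactants: 23 (1R,2S,3R,4R)-2-acetoxy-3-ethenyl-2,4-dimethyl-4-(2-oxoethyl)cyclohexyl (2S,3R)-2,3-dimethyloxirane-2-carboxylate; 26 3-methyl-3-(triethylsilyloxy)but-1-en-2-yl trifluoromethanesulfonate
Product: 27 (1R,2S,3R,4R)-2-acetoxy-3-ethenyl-4-[2-hydroxy-4-methyl-3-methylidene-4-(triethylsilyloxy)pentyl]-2,4-dimethylcyclohexyl (2S,3R)-2,3-dimethyloxirane-2-carboxylate (both C8 epimers)
Conditions: CrCl2, NiCl2 (2 mol%), DMF, rt
Reagents that add atoms: none
Why: Nozaki–Hiyama–Kishi coupling: nickel inserts into the enol triflate, the alkenyl group passes to chromium(III) and adds to the aldehyde only, forming the C7–C8 bond; the reagent is non-basic and tolerant of esters, and the new carbinol centre is removed in step 21.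

Step 21
Reactants: 27 (1R,2S,3R,4R)-2-acetoxy-3-ethenyl-4-[2-hydroxy-4-methyl-3-methylidene-4-(triethylsilyloxy)pentyl]-2,4-dimethylcyclohexyl (2S,3R)-2,3-dimethyloxirane-2-carboxylate
Product: 28 (1R,2S,3R,4R)-2-acetoxy-3-ethenyl-2,4-dimethyl-4-[4-methyl-3-methylidene-2-oxo-4-(triethylsilyloxy)pentyl]cyclohexyl (2S,3R)-2,3-dimethyloxirane-2-carboxylate
Conditions: DMP, NaHCO3, CH2Cl2, 0 °C to rt
Reagents that add atoms: none
Why: Dess–Martin oxidation of the secondary allylic alcohol converges both epimers on the 2-substituted enone under neutral conditions that spare the silyl ether, the epoxide and the Michael-acceptor alkene.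

Step 22
Reactants: 28 (1R,2S,3R,4R)-2-acetoxy-3-ethenyl-2,4-dimethyl-4-[4-methyl-3-methylidene-2-oxo-4-(triethylsilyloxy)pentyl]cyclohexyl (2S,3R)-2,3-dimethyloxirane-2-carboxylate
Product: 29 (1S,2R,4aR,8aR)-1-acetoxy-1,4a-dimethyl-6-oxo-7-[2-(triethylsilyloxy)propan-2-yl]-1,2,3,4,4a,5,6,8a-octahydronaphthalen-2-yl (2S,3R)-2,3-dimethyloxirane-2-carboxylate
Conditions: second-generation Hoveyda–Grubbs catalyst (15 mol%, in portions), toluene (0.002 M), 90 °C, Ar sparge
Reagents that add atoms: none
Why: Ring-closing olefin metathesis: the catalyst exchanges its benzylidene for the monosubstituted C5 vinyl group, the resulting alkylidene adds intramolecularly across the 1,1-disubstituted enone alkene through a ruthenacyclobutane, and cycloreversion expels a ruthenium methylidene (ethene) and leaves the C6=C7 bond. The closest known reaction type is the metathesis closure of 2-substituted cyclohex-2-enones from α-methylene ketones, here with a fully substituted carbon on the alkene. Ring B closes as a six-membered carbocycle between two alkene arms on adjacent ring A carbons, so the new double bond is endocyclic. No stereocentre is formed; C5 and C10 are fixed and trans, so only the trans-fused decalin can result and C5 never becomes enolisable. The step needs initiation at the vinyl group rather than at the hindered, electron-poor alkene, and ring closure rather than intermolecular metathesis. The first follows from the substitution pattern; the second is helped by the quaternary carbons C4 and C10 flanking the tether, by high dilution and by removal of ethene. A phosphine-free catalyst is chosen because it tolerates electron-poor alkenes and re-initiates readily.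

Step 23
Reactants: 29 (1S,2R,4aR,8aR)-1-acetoxy-1,4a-dimethyl-6-oxo-7-[2-(triethylsilyloxy)propan-2-yl]-1,2,3,4,4a,5,6,8a-octahydronaphthalen-2-yl (2S,3R)-2,3-dimethyloxirane-2-carboxylate
Product: 30 (1S,2R,4aR,8aR)-1-acetoxy-7-(2-hydroxypropan-2-yl)-1,4a-dimethyl-6-oxo-1,2,3,4,4a,5,6,8a-octahydronaphthalen-2-yl (2S,3R)-2,3-dimethyloxirane-2-carboxylate
Conditions: HF·pyridine, pyridine, THF, 0 °C to rt
Reagents that add atoms: none
Why: Fluoride-mediated cleavage of the triethylsilyl ether under buffered, non-basic conditions, so the acetate should not migrate, the epoxide and the β-hydroxy enone stay intact and C5 is not epimerised.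

## Compound list

1 | pent-1-en-3-one | CCC(=O)C=C | starting material
2 | (Z)-3-(triisopropylsilyloxy)penta-1,3-diene | C/C=C(\O[Si](C(C)C)(C(C)C)C(C)C)C=C | intermediate
3 | (E)-4-acetoxy-2-methylbut-2-enal | CC(=O)OC/C=C(\C)C=O | starting material
4 | [(1S,6S)-6-formyl-2,6-dimethyl-3-(triisopropylsilyloxy)cyclohex-3-en-1-yl]methyl acetate (C2 epimers; not isolated) | O=C[C@@]1(C)CC=C(O[Si](C(C)C)(C(C)C)C(C)C)C(C)[C@@H]1COC(C)=O | intermediate
5 | [(1S,6S)-6-formyl-2,6-dimethyl-3-oxocyclohexyl]methyl acetate (C2 epimers) | O=C[C@@]1(C)CCC(=O)C(C)[C@@H]1COC(C)=O | intermediate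
6 | [(1S,6S)-6-formyl-2,6-dimethyl-3-(trimethylsilyloxy)cyclohex-2-en-1-yl]methyl acetate | O=C[C@@]1(C)CCC(O[Si](C)(C)C)=C(C)[C@@H]1COC(C)=O | intermediate
7 | [(1S,6S)-6-formyl-2,6-dimethyl-3-(trifluoromethanesulfonyloxy)cyclohex-2-en-1-yl]methyl acetate | O=C[C@@]1(C)CCC(OS(=O)(=O)C(F)(F)F)=C(C)[C@@H]1COC(C)=O | intermediate
8 | [(1S,6S)-6-formyl-2,6-dimethylcyclohex-2-en-1-yl]methyl acetate | O=C[C@@]1(C)CCC=C(C)[C@@H]1COC(C)=O | intermediate
9 | [(1S,6S)-6-ethynyl-2,6-dimethylcyclohex-2-en-1-yl]methanol | C#C[C@@]1(C)CCC=C(C)[C@@H]1CO | intermediate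
10 | (1R,2S,3S,4S)-4-ethynyl-3-(hydroxymethyl)-2,4-dimethylcyclohexane-1,2-diol | C#C[C@@]1(C)CC[C@@H](O)[C@@](C)(O)[C@@H]1CO | intermediate
11 | [(3aS,4S,5S,7aR)-5-ethynyl-2,2,3a,5-tetramethylhexahydro-1,3-benzodioxol-4-yl]methanol | C#C[C@@]1(C)CC[C@H]2OC(C)(C)O[C@@]2(C)[C@@H]1CO | intermediate
12 | (3aS,4R,5S,7aR)-5-ethynyl-2,2,3a,5-tetramethylhexahydro-1,3-benzodioxole-4-carbaldehyde | C#C[C@@]1(C)CC[C@H]2OC(C)(C)O[C@@]2(C)[C@@H]1C=O | intermediate
13 | (3aS,4R,5S,7aR)-4-ethenyl-5-ethynyl-2,2,3a,5-tetramethylhexahydro-1,3-benzodioxole | C#C[C@@]1(C)CC[C@H]2OC(C)(C)O[C@@]2(C)[C@@H]1C=C | intermediate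
14 | (1R,2S,3R,4S)-3-ethenyl-4-ethynyl-2,4-dimethylcyclohexane-1,2-diol | C#C[C@@]1(C)CC[C@@H](O)[C@@](C)(O)[C@@H]1C=C | intermediate
15 | tiglic acid, (E)-2-methylbut-2-enoic acid | C/C=C(\C)C(=O)O | starting material
16 | (E)-2-methylbut-2-en-1-ol | C/C=C(\C)CO | intermediate
17 | [(2R,3R)-2,3-dimethyloxiran-2-yl]methanol | OC[C@@]1(C)O[C@@H]1C | intermediate
18 | (2S,3R)-2,3-dimethyloxirane-2-carboxylic acid | OC(=O)[C@@]1(C)O[C@@H]1C | intermediate
19 | (2S,3R)-2,3-dimethyloxirane-2-carboxylic 2,4,6-trichlorobenzoic anhydride (not isolated) | O=C(OC(=O)c1c(Cl)cc(Cl)cc1Cl)[C@@]1(C)O[C@@H]1C | intermediate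
20 | (1R,2S,3R,4S)-3-ethenyl-4-ethynyl-2-hydroxy-2,4-dimethylcyclohexyl (2S,3R)-2,3-dimethyloxirane-2-carboxylate | C#C[C@@]1(C)CC[C@@H](OC(=O)[C@@]2(C)O[C@@H]2C)[C@@](C)(O)[C@@H]1C=C | intermediate
21 | (1R,2S,3R,4S)-2-acetoxy-3-ethenyl-4-ethynyl-2,4-dimethylcyclohexyl (2S,3R)-2,3-dimethyloxirane-2-carboxylate | C#C[C@@]1(C)CC[C@@H](OC(=O)[C@@]2(C)O[C@@H]2C)[C@@](C)(OC(C)=O)[C@@H]1C=C | intermediate
22 | (1R,2S,3R,4R)-2-acetoxy-4-[(E)-2-(dicyclohexylboranyl)ethenyl]-3-ethenyl-2,4-dimethylcyclohexyl (2S,3R)-2,3-dimethyloxirane-2-carboxylate (not isolated) | C1CCCCC1B(C1CCCCC1)/C=C/[C@@]1(C)CC[C@@H](OC(=O)[C@@]2(C)O[C@@H]2C)[C@@](C)(OC(C)=O)[C@@H]1C=C | intermediate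
23 | (1R,2S,3R,4R)-2-acetoxy-3-ethenyl-2,4-dimethyl-4-(2-oxoethyl)cyclohexyl (2S,3R)-2,3-dimethyloxirane-2-carboxylate | O=CC[C@@]1(C)CC[C@@H](OC(=O)[C@@]2(C)O[C@@H]2C)[C@@](C)(OC(C)=O)[C@@H]1C=C | intermediate
24 | 3-hydroxy-3-methylbutan-2-one | CC(=O)C(C)(C)O | starting material
25 | 3-methyl-3-(triethylsilyloxy)butan-2-one | CC(=O)C(C)(C)O[Si](CC)(CC)CC | intermediate
26 | 3-methyl-3-(triethylsilyloxy)but-1-en-2-yl trifluoromethanesulfonate | C=C(OS(=O)(=O)C(F)(F)F)C(C)(C)O[Si](CC)(CC)CC | intermediate
27 | (1R,2S,3R,4R)-2-acetoxy-3-ethenyl-4-[2-hydroxy-4-methyl-3-methylidene-4-(triethylsilyloxy)pentyl]-2,4-dimethylcyclohexyl (2S,3R)-2,3-dimethyloxirane-2-carboxylate (both C8 epimers) | C=C(C(C)(C)O[Si](CC)(CC)CC)C(O)C[C@@]1(C)CC[C@@H](OC(=O)[C@@]2(C)O[C@@H]2C)[C@@](C)(OC(C)=O)[C@@H]1C=C | intermediate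
28 | (1R,2S,3R,4R)-2-acetoxy-3-ethenyl-2,4-dimethyl-4-[4-methyl-3-methylidene-2-oxo-4-(triethylsilyloxy)pentyl]cyclohexyl (2S,3R)-2,3-dimethyloxirane-2-carboxylate | C=C(C(C)(C)O[Si](CC)(CC)CC)C(=O)C[C@@]1(C)CC[C@@H](OC(=O)[C@@]2(C)O[C@@H]2C)[C@@](C)(OC(C)=O)[C@@H]1C=C | intermediate
29 | (1S,2R,4aR,8aR)-1-acetoxy-1,4a-dimethyl-6-oxo-7-[2-(triethylsilyloxy)propan-2-yl]-1,2,3,4,4a,5,6,8a-octahydronaphthalen-2-yl (2S,3R)-2,3-dimethyloxirane-2-carboxylate | CC(=O)O[C@@]1(C)[C@@H]2C=C(C(C)(C)O[Si](CC)(CC)CC)C(=O)C[C@@]2(C)CC[C@H]1OC(=O)[C@@]1(C)O[C@@H]1C | intermediate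
30 | CNP0219255.1, (1S,2R,4aR,8aR)-1-acetoxy-7-(2-hydroxypropan-2-yl)-1,4a-dimethyl-6-oxo-1,2,3,4,4a,5,6,8a-octahydronaphthalen-2-yl (2S,3R)-2,3-dimethyloxirane-2-carboxylate | CC(=O)O[C@@]1(C)[C@@H]2C=C(C(C)(C)O)C(=O)C[C@@]2(C)CC[C@H]1OC(=O)[C@@]1(C)O[C@@H]1C | target

## Step count and least certain steps

Total step count: 23. Longest linear sequence: 18 (steps 1–11, 15–17, 20–23).

Step 22 (key step). The alkylidene formed at the C5 vinyl group may fail to add to the 1,1-disubstituted alkene, which is both electron-poor and attached to a fully substituted carbon, so that catalyst decay, alkene isomerisation or intermolecular metathesis overtakes ring closure. Fallback: the ring is closed one oxidation level lower, starting from dienol 27. There the alkene is no longer conjugated and a free allylic hydroxyl is next to it, both of which favour metathesis; the same catalyst should give the bicyclic allylic alcohol (1S,2R,4aR,8aR)-1-acetoxy-6-hydroxy-1,4a-dimethyl-7-[2-(triethylsilyloxy)propan-2-yl]-1,2,3,4,4a,5,6,8a-octahydronaphthalen-2-yl (2S,3R)-2,3-dimethyloxirane-2-carboxylate F1, and Dess–Martin oxidation of F1 rejoins the route at 29.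

Step 2. Facial discrimination or rate may be poor, because the enal is trisubstituted and carries a β-substituent, and the silyl dienol ether may be consumed by acid-induced decomposition before it cycloadds. Fallback: from 2 and 3 the cycloaddition is run with an achiral Lewis acid (Me2AlCl, CH2Cl2, −78 °C). The relative configuration is still fixed by the alkene geometry, so the product is 4 together with its mirror image [(1R,6R)-6-formyl-2,6-dimethyl-3-(triisopropylsilyloxy)cyclohex-3-en-1-yl]methyl acetate F2. The same acidic work-up gives 5 together with [(1R,6R)-6-formyl-2,6-dimethyl-3-oxocyclohexyl]methyl acetate F3, and preparative chromatography on a chiral stationary phase separates them, rejoining the route at 5.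

Step 3. Enolisation may not go cleanly to the more substituted side, since the C5 substituent strains the tetrasubstituted enol ether, and the C2=C3 isomer would then be carried into the triflate. Fallback: from 5, acid-catalysed bromination (pyridinium tribromide, AcOH) takes the more substituted enol irreversibly and should give the tertiary bromide [(1S,6S)-2-bromo-6-formyl-2,6-dimethyl-3-oxocyclohexyl]methyl acetate F4; zinc and chlorotrimethylsilane then generate and silylate the enolate at the carbon that carried bromine, rejoining the route at 6.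

Step 17. Loss of chemoselectivity is the main danger: the borane may also add to the C5 vinyl group, or a second equivalent may add to the alkenylborane. Fallback: from 21, copper-catalysed protoboration (CuCl, Xantphos, NaOt-Bu cat., B2pin2, MeOH, THF), which acts on terminal alkynes and leaves unactivated alkenes alone, should give (1R,2S,3R,4R)-2-acetoxy-3-ethenyl-2,4-dimethyl-4-[(E)-2-(4,4,5,5-tetramethyl-1,3,2-dioxaborolan-2-yl)ethenyl]cyclohexyl (2S,3R)-2,3-dimethyloxirane-2-carboxylate F5; oxidation with sodium perborate rejoins the route at 23.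

Step 20. Oxidative addition and transfer of the alkenyl group next to a fully substituted carbon may be slow, and prolonged exposure to chromium(II) could begin to reduce the epoxy ester. Fallback: from ketone 25, condensation with 2,4,6-triisopropylbenzenesulfonyl hydrazide gives N'-[3-methyl-3-(triethylsilyloxy)butan-2-ylidene]-2,4,6-triisopropylbenzenesulfonohydrazide F6. Two equivalents of n-BuLi (Shapiro reaction) convert it into [3-methyl-3-(triethylsilyloxy)but-1-en-2-yl]lithium F7, which is added at −78 °C to aldehyde 23, the only fast electrophile next to a hindered ester and a tertiary acetate; this rejoins the route at 27.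

## Further compounds

F1 | step 22 | (1S,2R,4aR,8aR)-1-acetoxy-6-hydroxy-1,4a-dimethyl-7-[2-(triethylsilyloxy)propan-2-yl]-1,2,3,4,4a,5,6,8a-octahydronaphthalen-2-yl (2S,3R)-2,3-dimethyloxirane-2-carboxylate (both C6 epimers) | CC(=O)O[C@@]1(C)[C@@H]2C=C(C(C)(C)O[Si](CC)(CC)CC)C(O)C[C@@]2(C)CC[C@H]1OC(=O)[C@@]1(C)O[C@@H]1C
F2 | step 2 | [(1R,6R)-6-formyl-2,6-dimethyl-3-(triisopropylsilyloxy)cyclohex-3-en-1-yl]methyl acetate (C2 epimers) | O=C[C@]1(C)CC=C(O[Si](C(C)C)(C(C)C)C(C)C)C(C)[C@H]1COC(C)=O
F3 | step 2 | [(1R,6R)-6-formyl-2,6-dimethyl-3-oxocyclohexyl]methyl acetate (C2 epimers) | O=C[C@]1(C)CCC(=O)C(C)[C@H]1COC(C)=O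
F4 | step 3 | [(1S,6S)-2-bromo-6-formyl-2,6-dimethyl-3-oxocyclohexyl]methyl acetate (C2 epimers) | O=C[C@@]1(C)CCC(=O)C(C)(Br)[C@@H]1COC(C)=O
F5 | step 17 | (1R,2S,3R,4R)-2-acetoxy-3-ethenyl-2,4-dimethyl-4-[(E)-2-(4,4,5,5-tetramethyl-1,3,2-dioxaborolan-2-yl)ethenyl]cyclohexyl (2S,3R)-2,3-dimethyloxirane-2-carboxylate | CC1(C)OB(/C=C/[C@@]2(C)CC[C@@H](OC(=O)[C@@]3(C)O[C@@H]3C)[C@@](C)(OC(C)=O)[C@@H]2C=C)OC1(C)C
F6 | step 20 | N'-[3-methyl-3-(triethylsilyloxy)butan-2-ylidene]-2,4,6-triisopropylbenzenesulfonohydrazide | CC(=NNS(=O)(=O)c1c(C(C)C)cc(C(C)C)cc1C(C)C)C(C)(C)O[Si](CC)(CC)CC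
F7 | step 20 | [3-methyl-3-(triethylsilyloxy)but-1-en-2-yl]lithium | [Li]C(=C)C(C)(C)O[Si](CC)(CC)CC
A1 | alternative 1 | germacrone, (3E,7E)-3,7-dimethyl-10-(propan-2-ylidene)cyclodeca-3,7-dien-1-one | O=C1C/C(C)=C/CC/C(C)=C/CC1=C(C)C
A2 | alternative 1 | eudesma-3,7(11)-dien-8-one (5α-H, 10β-methyl) | CC1=CCC[C@]2(C)CC(=O)C(=C(C)C)C[C@@H]12
A3 | alternative 2 | methyl 5-(2-methyl-6-oxocyclohex-1-en-1-yl)-3-oxopentanoate | COC(=O)CC(=O)CCC1=C(C)CCCC1=O
A4 | alternative 2 | methyl 2-hydroxy-8a-methyl-5-oxo-3,4,4a,5,6,7,8,8a-octahydronaphthalene-1-carboxylate (enol form, trans-fused) | O=C1[C@@H]2CCC(O)=C(C(=O)OC)[C@@]2(C)CCC1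
A5 | alternative 3 | (7E)-9-(tert-butyldimethylsilyloxy)-7-methyldeca-1,7,9-trien-3-one | C=CC(=O)CCC/C(C)=C/C(=C)O[Si](C)(C)C(C)(C)C
A6 | alternative 3 | trans-6-(tert-butyldimethylsilyloxy)-4a-methyl-3,4,4a,7,8,8a-hexahydronaphthalen-1(2H)-one (5α-H, 10β-methyl) | O=C1[C@@H]2CCC(O[Si](C)(C)C(C)(C)C)=C[C@@]2(C)CCC1
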